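**Plan**

- Retrosynthesis: C8=C17 goes back to an 8-ketone and the C15 acid to a primary alcohol. The C4–C5 bond of ring A is then cut with C19 returned to O7, which gives a bridged ten-membered lactone on ring B. Further cuts are the lactone C19–O7 bond, C1=C2 (Wittig), the ring B bonds C5–C10 and C8–C9 (Diels–Alder) and C9=C10 (Wittig).
- Enabling feature: the C19 carboxyl sits on quaternary C4, and C4 is bonded to C5, which is allylic to C6=C7 once ring B carries oxygen at C7 and C8. This γ,δ-unsaturated acid is the product pattern of an ester enolate Claisen shift of a C7 allylic ester.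
- Forward order: C9 aldehyde from (R)-linalool, (E)-enal, ring B by enantioselective Diels–Alder reaction, C1–C4/C19 arm by Wittig reaction, ring B enone with 8α- and 7β-oxygen, lactone, ring A by ring contraction, then hydrogenation, desilylation, oxidation and methylenation.
- Stereochemistry: C13 comes from (R)-linalool; C9 and C10 from the enal geometry and the chiral Diels–Alder catalyst; C8 and C7 from substrate control; C5 and C4 from the sigmatropic shift.

Key step: step 16

Remark (convention): positions carry labdane numbers (C17 exocyclic methylene carbon, C18 methyl on C4, C19 carboxyl on C4, C20 methyl on C10); β is the face of ring B that carries C20; "SC" is the C9 side chain (3R)-3,5-bis(tert-butyldimethylsilyloxy)-3-methylpentyl (C11–C15); TBSO is tert-butyldimethylsilyloxy; in the seco-norlabdane names C9 (side chain β) and C10 (methyl β) have the labdane configuration.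

Remark (assumption): C4 is carried as both epimers from 13 to 23 (its SMILES descriptor is left open), which is harmless because C4 becomes trigonal in step 16.

Remark (assumption): the (R)-prolinol-derived oxazaborolidinium ion is taken to expose the C2-Si face of enal 8, as its binding model for 2-substituted enals predicts; its antipode would be used otherwise.

**Route**

Step 1
Reactants: 1 (R)-(−)-linalool
Product: 3 (3R)-3,7-dimethyloct-6-ene-1,3-diol, via B-alkyl-9-BBN adduct 2 (not isolated)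
Conditions: 9-BBN (2.2 equiv), THF, 0 °C to rt; then NaOH, H2O2, H2O, 0 °C to rt
Reagents that add atoms: hydrogen peroxide, OO
Why: Hydroboration–oxidation with the bulky borane should take place only at the monosubstituted vinyl group, with anti-Markovnikov regiochemistry, and leave the trisubstituted alkene and the C13 carbinol centre of linalool untouched.

Step 2
Reactants: 3 (3R)-3,7-dimethyloct-6-ene-1,3-diol
Product: 4 (3R)-1,3-bis(tert-butyldimethylsilyloxy)-3,7-dimethyloct-6-ene
Conditions: TBSOTf (2.6 equiv), 2,6-lutidine, CH2Cl2, −78 to 0 °C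
Reagents that add atoms: tert-butyldimethylsilyl triflate, CC(C)(C)[Si](C)(C)OS(=O)(=O)C(F)(F)F
Why: Silyl ether formation with the silyl triflate is forceful enough to cap the tertiary C13 hydroxyl together with the primary C15 hydroxyl in one operation.

Step 3
Reactants: 4 (3R)-1,3-bis(tert-butyldimethylsilyloxy)-3,7-dimethyloct-6-ene
Product: 6 (4R)-4,6-bis(tert-butyldimethylsilyloxy)-4-methylhexanal, via secondary ozonide 5 (not isolated)
Conditions: O3, CH2Cl2, −78 °C; then PPh3, −78 °C to rt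
Reagents that add atoms: ozone, [O-][O+]=O
Why: Ozonolysis with reductive work-up cleaves the only alkene and releases C9 as the aldehyde.

Step 4
Reactants: 6 (4R)-4,6-bis(tert-butyldimethylsilyloxy)-4-methylhexanal; 7 2-(triphenylphosphoranylidene)propanal
Product: 8 (2E,6R)-6,8-bis(tert-butyldimethylsilyloxy)-2,6-dimethyloct-2-enal
Conditions: toluene, 90 °C
Reagents that add atoms: none
Why: Wittig olefination with the stabilised ylide should give the (E)-2-methyl-2-enal, which brings in C10, C20 and C1 and fixes the geometry that becomes the C9/C10 relative configuration.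

Step 5
Reactants: 9 methyl vinyl ketone
Product: 10 2-(triisopropylsilyloxy)buta-1,3-diene
Conditions: TIPSOTf, Et3N, CH2Cl2, 0 °C
Reagents that add atoms: triisopropylsilyl triflate, CC(C)[Si](C(C)C)(C(C)C)OS(=O)(=O)C(F)(F)F
Why: Silyl enol ether formation by soft enolisation of the methyl ketone gives the 2-silyloxydiene that carries C5–C8.

Step 6
Reactants: 8 (2E,6R)-6,8-bis(tert-butyldimethylsilyloxy)-2,6-dimethyloct-2-enal; 10 2-(triisopropylsilyloxy)buta-1,3-diene
Product: 11 (1S,6S)-1-methyl-6-SC-4-(triisopropylsilyloxy)cyclohex-3-ene-1-carbaldehyde (10β-methyl, 9β-SC)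
Conditions: (R)-o-tolyl-oxazaborolidine from (R)-α,α-diphenylprolinol (20 mol%), HN(SO2CF3)2 (20 mol%), CH2Cl2, −78 to −40 °C
Reagents that add atoms: none
Why: Enantioselective Diels–Alder reaction under chiral oxazaborolidinium catalysis, in which the nucleophilic CH2 terminus of the silyl enol ether bonds to C9 and the other terminus to C10 ("para" orientation), the E geometry places the side chain cis to the C10 methyl, and addition to the C2-Si face of the bound s-trans enal sets C9 and C10 absolutely.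

Step 7
Reactants: 12 methyl 4-bromo-2-methylbutanoate (racemic)
Product: 13 (4-methoxy-3-methyl-4-oxobutyl)triphenylphosphonium bromide
Conditions: PPh3, MeCN, reflux
Reagents that add atoms: triphenylphosphine, c1ccc(cc1)P(c1ccccc1)c1ccccc1
Why: SN2 quaternisation of the phosphine by the primary bromide gives the Wittig salt that carries C2, C3, C4, C18 and C19.

Step 8
Reactants: 11 (1S,6S)-1-methyl-6-SC-4-(triisopropylsilyloxy)cyclohex-3-ene-1-carbaldehyde; 13 (4-methoxy-3-methyl-4-oxobutyl)triphenylphosphonium bromide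
Product: 15 methyl (1Z,13R)-13,15-bis(TBSO)-7-(triisopropylsilyloxy)-4,5-seco-17-norlabda-1,6-dien-19-oate (C4 epimers), via phosphorus ylide 14 (not isolated)
Conditions: NaN(SiMe3)2, THF, −78 to 0 °C; then 11, −78 °C to rt
Reagents that add atoms: none
Why: Wittig olefination of the hindered, non-enolisable aldehyde with the non-stabilised ylide attaches the C2–C4/C19 arm as a (Z)-alkene, whose geometry is irrelevant because it is hydrogenated next.

Step 9
Reactants: 15 methyl (1Z,13R)-13,15-bis(TBSO)-7-(triisopropylsilyloxy)-4,5-seco-17-norlabda-1,6-dien-19-oate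
Product: 16 methyl (13R)-13,15-bis(TBSO)-7-(triisopropylsilyloxy)-4,5-seco-17-norlabd-6-en-19-oate (C4 epimers)
Conditions: H2 (1 atm), RhCl(PPh3)3 (5 mol%), toluene/EtOH, rt
Reagents that add atoms: none
Why: Homogeneous hydrogenation should reduce the 1,2-disubstituted alkene and spare the trisubstituted, electron-rich and shielded silyl enol ether.

Step 10
Reactants: 16 methyl (13R)-13,15-bis(TBSO)-7-(triisopropylsilyloxy)-4,5-seco-17-norlabd-6-en-19-oate
Product: 17 methyl (13R)-13,15-bis(TBSO)-7-oxo-4,5-seco-17-norlabd-5-en-19-oate (C4 epimers)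
Conditions: Pd(OAc)2 (1.1 equiv), MeCN/DMSO, 40 °C
Reagents that add atoms: none
Why: Saegusa–Ito oxidation, in which palladation of the regiodefined silyl enol ether at C6 and β-hydride loss from C5, the only carbon that can supply it, give the C5=C6 enone.

Step 11
Reactants: 17 methyl (13R)-13,15-bis(TBSO)-7-oxo-4,5-seco-17-norlabd-5-en-19-oate
Product: 19 methyl (13R)-8α-hydroxy-13,15-bis(TBSO)-7-oxo-4,5-seco-17-norlabd-5-en-19-oate (C4 epimers), via potassium dienolate 18 (not isolated)
Conditions: KN(SiMe3)2 (1.1 equiv), THF, −78 °C; then 2-(phenylsulfonyl)-3-phenyloxaziridine, −78 °C; aq. NH4Cl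
Reagents that add atoms: 2-(phenylsulfonyl)-3-phenyloxaziridine, O=S(=O)(c1ccccc1)N1OC1c1ccccc1
Why: Kinetic deprotonation at C8, the only enolisable position of the enone (C10 is quaternary and the ester α-proton is less acidic), followed by oxaziridine hydroxylation of the enolate (Davis oxidation) from the α face, away from the adjacent 9β side chain and the axial 10β methyl, should give the 8α-alcohol.

Step 12
Reactants: 19 methyl (13R)-8α-hydroxy-13,15-bis(TBSO)-7-oxo-4,5-seco-17-norlabd-5-en-19-oate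
Product: 20 methyl (13R)-8α,13,15-tris(TBSO)-7-oxo-4,5-seco-17-norlabd-5-en-19-oate (C4 epimers)
Conditions: TBSCl, imidazole, DMF, rt
Reagents that add atoms: tert-butyldimethylsilyl chloride, CC(C)(C)[Si](C)(C)Cl
Why: Silyl ether formation at the secondary hydroxyl under conditions that do not enolise the ketone.

Step 13
Reactants: 20 methyl (13R)-8α,13,15-tris(TBSO)-7-oxo-4,5-seco-17-norlabd-5-en-19-oate
Product: 21 methyl (13R)-7β-hydroxy-8α,13,15-tris(TBSO)-4,5-seco-17-norlabd-5-en-19-oate (C4 epimers)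
Conditions: NaBH4, CeCl3·7H2O, MeOH, −78 to −40 °C
Reagents that add atoms: none
Why: Luche reduction is 1,2-selective, and axial delivery of hydride to C7 from the α face, anti to the axial C8–H, should give the equatorial 7β-alcohol trans to the 8α-silyloxy group.

Step 14
Reactants: 21 methyl (13R)-7β-hydroxy-8α,13,15-tris(TBSO)-4,5-seco-17-norlabd-5-en-19-oate
Product: 22 (13R)-7β-hydroxy-8α,13,15-tris(TBSO)-4,5-seco-17-norlabd-5-en-19-oic acid (C4 epimers)
Conditions: Me3SnOH (8 equiv), 1,2-dichloroethane, 70 °C; then 0.1 M HCl wash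
Reagents that add atoms: trimethyltin hydroxide, C[Sn](C)(C)O
Why: Ester hydrolysis with the tin hydroxide proceeds under near-neutral conditions, so that the C8 silyl group should not migrate to the neighbouring C7 hydroxyl as it might under alkaline saponification.

Step 15
Reactants: 22 (13R)-7β-hydroxy-8α,13,15-tris(TBSO)-4,5-seco-17-norlabd-5-en-19-oic acid
Product: 23 (13R)-8α,13,15-tris(TBSO)-4,5-seco-17-norlabd-5-en-19,7β-olide (bridged ten-membered lactone; C4 epimers)
Conditions: 2-methyl-6-nitrobenzoic anhydride (1.5 equiv), DMAP (3 equiv), Et3N, CH2Cl2, 1 mM, slow addition of 22 over 12 h, rt to 40 °C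
Reagents that add atoms: none
Why: Shiina macrolactonisation, in which the mixed anhydride acylates the 7β-hydroxyl under high dilution and closes the ten-membered ring without touching a stereocentre.

Step 16
Reactants: 23 (13R)-8α,13,15-tris(TBSO)-4,5-seco-17-norlabd-5-en-19,7β-olide
Product: 26 (13R)-8α,13,15-tris(TBSO)-17-norlabd-6-en-19-oic acid (5α-H; 4β-carboxyl), via silyl ketene acetal 24 (not isolated), via trimethylsilyl ester 25 (not isolated)
Conditions: KN(SiMe3)2 (1.5 equiv), Me3SiCl/Et3N (premixed, 4 equiv), THF/toluene, −78 °C to rt, then up to 110 °C; dilute HCl work-up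
Reagents that add atoms: none
Why: Proposed new method: the base with internal Me3SiCl should convert lactone 23 into silyl ketene acetal 24, whose C4 then bonds to C5 across C5=C6 while the C7–O bond breaks and the alkene moves to C6=C7, a concerted suprafacial [3,3] shift that leaves C19 as silyl ester 25 and, after mild hydrolysis, as acid 26. The closest known reaction type is the Ireland–Claisen ring contraction of monocyclic medium and large allylic lactones to 2-vinylcycloalkanecarboxylic acids; here the allyl unit lies inside ring B, so the lactone is bridged and the shift has no direct precedent. Ring A closes by transannular C4–C5 bond formation, formally a 6-(enolexo)-exo-trig attack, as the ten-membered lactone contracts to the six-membered carbocycle. C5 is controlled by the 7β-oxygen, because the new bond must form on the face the oxygen leaves, and since the C1 arm sits on the α face of C10 this gives the trans ring fusion (H5 α). C4 is controlled by the two tethers: C19 stays tied to O7 on the C6 side of C5 and C3 to C10 on the other side, so only a boat-like array from the ketene acetal with C3 cis to the ring oxygen, or its chair-like counterpart from the trans isomer, can be reached, and both put C19 axial (β, syn to C20) and C18 equatorial. The step needs enolisation only at C4 and a shift that outruns fragmentation of the enolate; the lack of other acidic C–H bonds, silylation in situ at −78 °C and release of the strain of the bridged lactone should secure this, and heating in toluene is provided because ring B must pass through a boat conformation.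

Step 17
Reactants: 26 (13R)-8α,13,15-tris(TBSO)-17-norlabd-6-en-19-oic acid
Product: 27 (13R)-8α,13,15-tris(TBSO)-17-norlabdan-19-oic acid
Conditions: H2 (1 atm), 10% Pd/C, EtOAc, rt
Reagents that add atoms: none
Why: Heterogeneous hydrogenation of the cis-disubstituted C6=C7 alkene creates no stereocentre and should leave the silyl ethers and the acid intact.

Step 18
Reactants: 27 (13R)-8α,13,15-tris(TBSO)-17-norlabdan-19-oic acid
Product: 28 (13R)-8α,13,15-trihydroxy-17-norlabdan-19-oic acid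
Conditions: HF (48% aq.), MeCN, rt to 40 °C
Reagents that add atoms: none
Why: Fluoride-driven cleavage of all three silyl ethers, the tertiary one included, is driven by Si–F bond formation and is tolerated by the saturated decalin acid.

Step 19
Reactants: 28 (13R)-8α,13,15-trihydroxy-17-norlabdan-19-oic acid
Product: 29 (13R)-13-hydroxy-8-oxo-17-norlabdane-15,19-dioic acid
Conditions: TEMPO (0.3 equiv), PhI(OAc)2 (4 equiv), MeCN/H2O (1:1), rt
Reagents that add atoms: water, O
Why: Oxoammonium (TEMPO) oxidation should convert the secondary C8 alcohol into the ketone and the primary C15 alcohol, through the aldehyde hydrate, into the acid, while the tertiary C13 alcohol cannot be oxidised.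

Step 20
Reactants: 29 (13R)-13-hydroxy-8-oxo-17-norlabdane-15,19-dioic acid
Product: 30 (13R)-13-hydroxylabd-8(17)-ene-15,19-dioic acid (target, CNP0126190.2)
Conditions: Ph3PCH3Br (8 equiv), KOtBu (7.5 equiv), THF, 0 °C to reflux; then dilute HCl
Reagents that add atoms: methyltriphenylphosphonium bromide, C[P+](c1ccccc1)(c1ccccc1)c1ccccc1.[Br-]
Why: Wittig methylenation with excess ylide, the acids being carried as carboxylates, installs C17 at the hindered ketone, and any base-induced epimerisation at C9 should return the side chain to the more stable equatorial 9β position.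

**Compound list**

1 | (R)-(−)-linalool | C=C[C@](C)(O)CCC=C(C)C | starting material
2 | (3S)-1-(9-borabicyclo[3.3.1]nonan-9-yl)-3,7-dimethyloct-6-en-3-ol | CC(C)=CCC[C@@](C)(O)CCB1C2CCCC1CCC2 | intermediate
3 | (3R)-3,7-dimethyloct-6-ene-1,3-diol | CC(C)=CCC[C@@](C)(O)CCO | intermediate
4 | (3R)-1,3-bis(tert-butyldimethylsilyloxy)-3,7-dimethyloct-6-ene | CC(C)=CCC[C@@](C)(O[Si](C)(C)C(C)(C)C)CCO[Si](C)(C)C(C)(C)C | intermediate
5 | secondary ozonide of 4 (3,3-dimethyl-5-SC-1,2,4-trioxolane) | CC1(C)OOC(CC[C@@](C)(O[Si](C)(C)C(C)(C)C)CCO[Si](C)(C)C(C)(C)C)O1 | intermediate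
6 | (4R)-4,6-bis(tert-butyldimethylsilyloxy)-4-methylhexanal | O=CCC[C@@](C)(O[Si](C)(C)C(C)(C)C)CCO[Si](C)(C)C(C)(C)C | intermediate
7 | 2-(triphenylphosphoranylidene)propanal | CC(C=O)=P(c1ccccc1)(c1ccccc1)c1ccccc1 | starting material
8 | (2E,6R)-6,8-bis(tert-butyldimethylsilyloxy)-2,6-dimethyloct-2-enal | O=C/C(C)=C/CC[C@@](C)(O[Si](C)(C)C(C)(C)C)CCO[Si](C)(C)C(C)(C)C | intermediate
9 | methyl vinyl ketone | C=CC(C)=O | starting material
10 | 2-(triisopropylsilyloxy)buta-1,3-diene | C=CC(=C)O[Si](C(C)C)(C(C)C)C(C)C | intermediate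
11 | (1S,6S)-1-methyl-6-SC-4-(triisopropylsilyloxy)cyclohex-3-ene-1-carbaldehyde | C1C(O[Si](C(C)C)(C(C)C)C(C)C)=CC[C@](C)(C=O)[C@H]1CC[C@@](C)(O[Si](C)(C)C(C)(C)C)CCO[Si](C)(C)C(C)(C)C | intermediate
12 | methyl 4-bromo-2-methylbutanoate (racemic) | COC(=O)C(C)CCBr | starting material
13 | (4-methoxy-3-methyl-4-oxobutyl)triphenylphosphonium bromide | COC(=O)C(C)CC[P+](c1ccccc1)(c1ccccc1)c1ccccc1.[Br-] | intermediate
14 | methyl 2-methyl-4-(triphenylphosphoranylidene)butanoate | COC(=O)C(C)CC=P(c1ccccc1)(c1ccccc1)c1ccccc1 | intermediate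
15 | methyl (1Z,13R)-13,15-bis(TBSO)-7-(triisopropylsilyloxy)-4,5-seco-17-norlabda-1,6-dien-19-oate (C4 epimers) | C1C(O[Si](C(C)C)(C(C)C)C(C)C)=CC[C@](C)(/C=C\CC(C)C(=O)OC)[C@H]1CC[C@@](C)(O[Si](C)(C)C(C)(C)C)CCO[Si](C)(C)C(C)(C)C | intermediate
16 | methyl (13R)-13,15-bis(TBSO)-7-(triisopropylsilyloxy)-4,5-seco-17-norlabd-6-en-19-oate (C4 epimers) | C1C(O[Si](C(C)C)(C(C)C)C(C)C)=CC[C@](C)(CCCC(C)C(=O)OC)[C@H]1CC[C@@](C)(O[Si](C)(C)C(C)(C)C)CCO[Si](C)(C)C(C)(C)C | intermediate
17 | methyl (13R)-13,15-bis(TBSO)-7-oxo-4,5-seco-17-norlabd-5-en-19-oate (C4 epimers) | C1C(=O)C=C[C@](C)(CCCC(C)C(=O)OC)[C@H]1CC[C@@](C)(O[Si](C)(C)C(C)(C)C)CCO[Si](C)(C)C(C)(C)C | intermediate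
18 | potassium 5,7-dienolate of 17 (O7–K; C5=C6 and C7=C8) | [K+].[O-]C1=C[C@H](CC[C@@](C)(O[Si](C)(C)C(C)(C)C)CCO[Si](C)(C)C(C)(C)C)[C@@](C)(CCCC(C)C(=O)OC)C=C1 | intermediate
19 | methyl (13R)-8α-hydroxy-13,15-bis(TBSO)-7-oxo-4,5-seco-17-norlabd-5-en-19-oate (C4 epimers) | O[C@@H]1C(=O)C=C[C@](C)(CCCC(C)C(=O)OC)[C@H]1CC[C@@](C)(O[Si](C)(C)C(C)(C)C)CCO[Si](C)(C)C(C)(C)C | intermediate
20 | methyl (13R)-8α,13,15-tris(TBSO)-7-oxo-4,5-seco-17-norlabd-5-en-19-oate (C4 epimers) | CC(C)(C)[Si](C)(C)O[C@@H]1C(=O)C=C[C@](C)(CCCC(C)C(=O)OC)[C@H]1CC[C@@](C)(O[Si](C)(C)C(C)(C)C)CCO[Si](C)(C)C(C)(C)C | intermediate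
21 | methyl (13R)-7β-hydroxy-8α,13,15-tris(TBSO)-4,5-seco-17-norlabd-5-en-19-oate (C4 epimers) | CC(C)(C)[Si](C)(C)O[C@@H]1[C@@H](O)C=C[C@](C)(CCCC(C)C(=O)OC)[C@H]1CC[C@@](C)(O[Si](C)(C)C(C)(C)C)CCO[Si](C)(C)C(C)(C)C | intermediate
22 | (13R)-7β-hydroxy-8α,13,15-tris(TBSO)-4,5-seco-17-norlabd-5-en-19-oic acid (C4 epimers) | CC(C)(C)[Si](C)(C)O[C@@H]1[C@@H](O)C=C[C@](C)(CCCC(C)C(=O)O)[C@H]1CC[C@@](C)(O[Si](C)(C)C(C)(C)C)CCO[Si](C)(C)C(C)(C)C | intermediate
23 | (13R)-8α,13,15-tris(TBSO)-4,5-seco-17-norlabd-5-en-19,7β-olide (C4 epimers) | CC(C)(C)[Si](C)(C)O[C@@H]1[C@H]2OC(=O)C(C)CCC[C@@](C)(C=C2)[C@H]1CC[C@@](C)(O[Si](C)(C)C(C)(C)C)CCO[Si](C)(C)C(C)(C)C | intermediate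
24 | trimethylsilyl ketene acetal of 23 (C19=C4; ring double-bond geometry left open) | CC(C)(C)[Si](C)(C)O[C@@H]1[C@H]2OC(O[Si](C)(C)C)=C(C)CCC[C@@](C)(C=C2)[C@H]1CC[C@@](C)(O[Si](C)(C)C(C)(C)C)CCO[Si](C)(C)C(C)(C)C | intermediate
25 | trimethylsilyl (13R)-8α,13,15-tris(TBSO)-17-norlabd-6-en-19-oate | CC(C)(C)[Si](C)(C)O[C@@H]1C=C[C@@H]2[C@](C)(CCC[C@]2(C)C(=O)O[Si](C)(C)C)[C@H]1CC[C@@](C)(O[Si](C)(C)C(C)(C)C)CCO[Si](C)(C)C(C)(C)C | intermediate
26 | (13R)-8α,13,15-tris(TBSO)-17-norlabd-6-en-19-oic acid | CC(C)(C)[Si](C)(C)O[C@@H]1C=C[C@@H]2[C@](C)(CCC[C@]2(C)C(=O)O)[C@H]1CC[C@@](C)(O[Si](C)(C)C(C)(C)C)CCO[Si](C)(C)C(C)(C)C | intermediate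
27 | (13R)-8α,13,15-tris(TBSO)-17-norlabdan-19-oic acid | CC(C)(C)[Si](C)(C)O[C@@H]1CC[C@@H]2[C@](C)(CCC[C@]2(C)C(=O)O)[C@H]1CC[C@@](C)(O[Si](C)(C)C(C)(C)C)CCO[Si](C)(C)C(C)(C)C | intermediate
28 | (13R)-8α,13,15-trihydroxy-17-norlabdan-19-oic acid | O[C@@H]1CC[C@@H]2[C@](C)(CCC[C@]2(C)C(=O)O)[C@H]1CC[C@@](C)(O)CCO | intermediate
29 | (13R)-13-hydroxy-8-oxo-17-norlabdane-15,19-dioic acid | O=C1CC[C@@H]2[C@](C)(CCC[C@]2(C)C(=O)O)[C@H]1CC[C@@](C)(O)CC(=O)O | intermediate
30 | (13R)-13-hydroxylabd-8(17)-ene-15,19-dioic acid | C=C1CC[C@@H]2[C@](C)(CCC[C@]2(C)C(=O)O)[C@H]1CC[C@@](C)(O)CC(=O)O | target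

**Step count and risks**

Total: 20 steps. Longest linear sequence: 18 steps from (R)-linalool (steps 1–4, 6 and 8–20); steps 5 and 7 prepare the diene and the phosphonium salt.

Steps most likely to fail:

1. Step 16 (the sigmatropic ring contraction). Ring B must pass through a boat in which the 7β-oxygen and the C10 methyl approach flagpole positions. If this raises the barrier too far, fragmentation of the enolate to a ketene and the C7 alkoxide, C-silylation, or plain return of the lactone on work-up could outrun the shift.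
   Fallback (known chemistry, from 11, returning at 27): the shift is run untethered and ring A is closed afterwards.
   - Methylenation of aldehyde 11 (Ph3PCH3Br, KOtBu) gives 1-ethenyl-1-methyl-6-SC-4-(triisopropylsilyloxy)cyclohex-3-ene F1.
   - Pd(OAc)2 as in step 10 gives 4-ethenyl-4-methyl-5-SC-cyclohex-2-en-1-one F2.
   - The reagents of steps 11–13 give in turn the 8α-hydroxy enone F3, its tert-butyldimethylsilyl ether F4 and the 7β-allylic alcohol F5.
   - Esterification with pent-4-enoic acid (dicyclohexylcarbodiimide, DMAP) gives the 7β-pent-4-enoate F6.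
   - An ordinary Ireland–Claisen rearrangement of this cyclohexenyl ester (LiN(iPr)2, Me3SiCl, THF, −78 to 60 °C) moves the acyl α-carbon to the β face of C5 and gives 2-[4α-TBSO-6-ethenyl-6-methyl-5-SC-cyclohex-2-en-1-yl]pent-4-enoic acid F7 (C4 epimers).
   - Ring-closing metathesis with the second-generation Grubbs catalyst joins the C10 vinyl and the allyl group and gives the trans-fused (13R)-8α,13,15-tris(TBSO)-17,18-dinorlabda-1,6-dien-19-oic acid F8.
   - Methylation of its dianion (LiN(iPr)2, 2.5 equiv, then MeI) from the α face, away from C20, gives (13R)-8α,13,15-tris(TBSO)-17-norlabda-1,6-dien-19-oic acid F9.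
   - Hydrogenation over Pd/C saturates both alkenes and gives 27.

2. Step 15 (lactonisation). Closing the ten-membered ring across ring B (C1 arm on the α face, oxygen on the β face) is slow, so intermolecular acylation to diolides and oligomers, or ketene formation from the activated acid, may win.
   Fallback (from 20, returning at 23): the ring is closed by C7–O bond formation with inversion instead of by acylation.
   - LiBH(sec-Bu)3 in THF at −78 °C attacks the ketone of 20 from the β face, anti to the 8α-silyloxy group, and gives methyl (13R)-7α-hydroxy-8α,13,15-tris(TBSO)-4,5-seco-17-norlabd-5-en-19-oate F10.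
   - Me3SnOH as in step 14 gives the 7α-hydroxy acid F11.
   - Mitsunobu lactonisation (PPh3, diisopropyl azodicarboxylate, toluene, high dilution) lets the carboxylate displace the activated 7α-oxygen with inversion and gives 23.

3. Step 6 (Diels–Alder). The β-branched, α-methyl enal may react slowly, so protodesilylation of the diene by the acidic catalyst could compete. Insufficient facial discrimination would give the C9/C10 diastereomer, which cannot be expected to separate from 11.
   Fallback (from 8, returning at 17): a more nucleophilic aminosilyloxy diene and a different catalyst class are used, and the Saegusa step is bypassed.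
   - 1-(Dimethylamino)-3-(tert-butyldimethylsilyloxy)buta-1,3-diene reacts with 8 in the presence of the trivalent chromium salen complex [N,N′-bis(3,5-di-tert-butylsalicylidene)cyclohexane-1,2-diaminato]CrSbF6, in the antipode that serves the C2-Si face, and gives 2-(dimethylamino)-1-methyl-6-SC-4-(tert-butyldimethylsilyloxy)cyclohex-3-ene-1-carbaldehyde F12.
   - Wittig reaction with ylide 14 gives the (Z)-alkenyl ester F13.
   - Hydrogenation with RhCl(PPh3)3 gives the saturated ester F14.
   - Dilute HCl in THF at 0 °C hydrolyses the silyl enol ether, eliminates dimethylamine and gives enone 17.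

Further compounds

F1 | step 16 | 1-ethenyl-1-methyl-6-SC-4-(triisopropylsilyloxy)cyclohex-3-ene (10β-methyl, 9β-SC) | C1C(O[Si](C(C)C)(C(C)C)C(C)C)=CC[C@](C)(C=C)[C@H]1CC[C@@](C)(O[Si](C)(C)C(C)(C)C)CCO[Si](C)(C)C(C)(C)C
F2 | step 16 | 4-ethenyl-4-methyl-5-SC-cyclohex-2-en-1-one | C1C(=O)C=C[C@](C)(C=C)[C@H]1CC[C@@](C)(O[Si](C)(C)C(C)(C)C)CCO[Si](C)(C)C(C)(C)C
F3 | step 16 | 4-ethenyl-6-hydroxy-4-methyl-5-SC-cyclohex-2-en-1-one (8α-hydroxy) | O[C@@H]1C(=O)C=C[C@](C)(C=C)[C@H]1CC[C@@](C)(O[Si](C)(C)C(C)(C)C)CCO[Si](C)(C)C(C)(C)C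
F4 | step 16 | 6-(tert-butyldimethylsilyloxy)-4-ethenyl-4-methyl-5-SC-cyclohex-2-en-1-one (8α-TBSO) | CC(C)(C)[Si](C)(C)O[C@@H]1C(=O)C=C[C@](C)(C=C)[C@H]1CC[C@@](C)(O[Si](C)(C)C(C)(C)C)CCO[Si](C)(C)C(C)(C)C
F5 | step 16 | 6-(tert-butyldimethylsilyloxy)-4-ethenyl-4-methyl-5-SC-cyclohex-2-en-1-ol (7β-hydroxy, 8α-TBSO) | CC(C)(C)[Si](C)(C)O[C@@H]1[C@@H](O)C=C[C@](C)(C=C)[C@H]1CC[C@@](C)(O[Si](C)(C)C(C)(C)C)CCO[Si](C)(C)C(C)(C)C
F6 | step 16 | 7β-pent-4-enoate of F5 | CC(C)(C)[Si](C)(C)O[C@@H]1[C@@H](OC(=O)CCC=C)C=C[C@](C)(C=C)[C@H]1CC[C@@](C)(O[Si](C)(C)C(C)(C)C)CCO[Si](C)(C)C(C)(C)C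
F7 | step 16 | 2-[4α-TBSO-6-ethenyl-6-methyl-5-SC-cyclohex-2-en-1-yl]pent-4-enoic acid (side arm on the β face of C5; C4 epimers) | CC(C)(C)[Si](C)(C)O[C@@H]1C=C[C@@H](C(CC=C)C(=O)O)[C@](C)(C=C)[C@H]1CC[C@@](C)(O[Si](C)(C)C(C)(C)C)CCO[Si](C)(C)C(C)(C)C
F8 | step 16 | (13R)-8α,13,15-tris(TBSO)-17,18-dinorlabda-1,6-dien-19-oic acid (C4 epimers) | CC(C)(C)[Si](C)(C)O[C@@H]1C=C[C@@H]2[C@](C)(C=CCC2C(=O)O)[C@H]1CC[C@@](C)(O[Si](C)(C)C(C)(C)C)CCO[Si](C)(C)C(C)(C)C
F9 | step 16 | (13R)-8α,13,15-tris(TBSO)-17-norlabda-1,6-dien-19-oic acid | CC(C)(C)[Si](C)(C)O[C@@H]1C=C[C@@H]2[C@](C)(C=CC[C@]2(C)C(=O)O)[C@H]1CC[C@@](C)(O[Si](C)(C)C(C)(C)C)CCO[Si](C)(C)C(C)(C)C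
F10 | step 15 | methyl (13R)-7α-hydroxy-8α,13,15-tris(TBSO)-4,5-seco-17-norlabd-5-en-19-oate (C4 epimers) | CC(C)(C)[Si](C)(C)O[C@@H]1[C@H](O)C=C[C@](C)(CCCC(C)C(=O)OC)[C@H]1CC[C@@](C)(O[Si](C)(C)C(C)(C)C)CCO[Si](C)(C)C(C)(C)C
F11 | step 15 | (13R)-7α-hydroxy-8α,13,15-tris(TBSO)-4,5-seco-17-norlabd-5-en-19-oic acid (C4 epimers) | CC(C)(C)[Si](C)(C)O[C@@H]1[C@H](O)C=C[C@](C)(CCCC(C)C(=O)O)[C@H]1CC[C@@](C)(O[Si](C)(C)C(C)(C)C)CCO[Si](C)(C)C(C)(C)C
F12 | step 6 | 2-(dimethylamino)-1-methyl-6-SC-4-(tert-butyldimethylsilyloxy)cyclohex-3-ene-1-carbaldehyde (amine-bearing carbon left open) | C1C(O[Si](C)(C)C(C)(C)C)=CC(N(C)C)[C@](C)(C=O)[C@H]1CC[C@@](C)(O[Si](C)(C)C(C)(C)C)CCO[Si](C)(C)C(C)(C)C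
F13 | step 6 | methyl (Z)-5-[2-(dimethylamino)-1-methyl-6-SC-4-(tert-butyldimethylsilyloxy)cyclohex-3-en-1-yl]-2-methylpent-4-enoate | C1C(O[Si](C)(C)C(C)(C)C)=CC(N(C)C)[C@](C)(/C=C\CC(C)C(=O)OC)[C@H]1CC[C@@](C)(O[Si](C)(C)C(C)(C)C)CCO[Si](C)(C)C(C)(C)C
F14 | step 6 | methyl 5-[2-(dimethylamino)-1-methyl-6-SC-4-(tert-butyldimethylsilyloxy)cyclohex-3-en-1-yl]-2-methylpentanoate | C1C(O[Si](C)(C)C(C)(C)C)=CC(N(C)C)[C@](C)(CCCC(C)C(=O)OC)[C@H]1CC[C@@](C)(O[Si](C)(C)C(C)(C)C)CCO[Si](C)(C)C(C)(C)C
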